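**Plan**

1. Numbering (bicyclo[3.2.1]octane core): C1 isobutyryl bridgehead, C2 CMe2, C3 CH–prenyl, C4 CH2, C5 prenyl bridgehead, C6 carbinol, C7 ring ketone, C8 bridge ketone. Ring A is C1–C2–C3–C4–C5–C8; ring B is C1–C7–C6–C5–C8.
2. Enabling feature: the two-carbon unit C7–C6 spans C1 and C5 across the C8 carbonyl. Moving C6 from C5 back to C8 turns ring B into a cyclobutane on the C1–C8 bond of ring A, which is the [2+2] adduct of a C1=C8 enone (C5 carbonyl, C8 silyloxy) with a ketene acetal.
3. Cuts, in retrosynthetic order: the Z-alkene (to an alkyne), C6–acyl (aldol) and C6–O; the two prenyl C=C bonds; C5–C6 (1,2-shift back to C8–C6) and C5–allyl; C1–C7 and C8–C6 together; then the C1 side chain, the C5 oxygen and the C3 chain of ring A, back to dimedone.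
4. Forward: ring A from dimedone (steps 1–10), cyclobutane by photocycloaddition (step 11), ring B by allyl addition and semipinacol shift (steps 12–13), then the prenyl groups, C6 hydroxylation, exo aldol with an ynal, oxidation and semihydrogenation.
5. Stereochemistry: C3 from a palladium-catalysed asymmetric allylation; C1 (and, through the suprafacial shift, C5) from addition of the ketene acetal to the enone face anti to the C3 chain; C6 from exo attack of the C6-oxy enolate; the Z-alkene from syn hydrogenation.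

Key step: step 11

Assumption and notation: carbinol centres that are destroyed later (C1 of 8, ring C6 and side-chain carbinol of 13, the side-chain carbinol up to 20, the C2 carbinol of 18, the propargylic carbinol of 29 and 30) are carried as epimer mixtures and written without descriptor, and the target is taken as the open-chain hydroxy enone drawn; TBS = tert-butyldimethylsilyl, TES = triethylsilyl.

**Route**

Step 1
Reactants: 1 dimedone (5,5-dimethylcyclohexane-1,3-dione)
Product: 2 3-isobutoxy-5,5-dimethylcyclohex-2-en-1-one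
Conditions: isobutanol, TsOH·H2O (cat.), toluene, reflux (Dean–Stark)
Reagents that add atoms: 2-methylpropan-1-ol, CC(C)CO
Why: Acid-catalysed vinylogous ester formation from the enolised 1,3-dione is driven by azeotropic removal of water and creates no stereocentre.

Step 2
Reactants: 2 3-isobutoxy-5,5-dimethylcyclohex-2-en-1-one
Product: 3 allyl 5-isobutoxy-3,3-dimethylcyclohexa-1,5-dien-1-yl carbonate
Conditions: LiN(iPr)2, TMEDA, THF, −78 °C; then allyl chloroformate, −78 to 0 °C
Reagents that add atoms: allyl chloroformate, C=CCOC(=O)Cl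
Why: Kinetic deprotonation of the vinylogous ester occurs at the α′ CH2 between C=O and CMe2, and the hindered cross-conjugated enolate is O-acylated by the chloroformate (enol carbonate formation), which fixes the site of the later allylation.

Step 3
Reactants: 3 allyl 5-isobutoxy-3,3-dimethylcyclohexa-1,5-dien-1-yl carbonate
Product: 4 (S)-6-allyl-3-isobutoxy-5,5-dimethylcyclohex-2-en-1-one
Conditions: Pd2(dba)3 (2.5 mol%), ANDEN-phenyl Trost ligand (6 mol%), 1,4-dioxane, rt
Reagents that add atoms: none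
Why: Decarboxylative asymmetric allylic alkylation (Tsuji–Trost type): zerovalent palladium ionises the enol carbonate, CO2 is lost and the enolate recombines with the π-allyl fragment at the α′ carbon inside the chiral ligand pocket, which sets the future C3 centre; the ligand antipode that delivers the S product is the one to be used.

Step 4
Reactants: 4 (S)-6-allyl-3-isobutoxy-5,5-dimethylcyclohex-2-en-1-one
Product: 6 (S)-6-(2-hydroxyethyl)-3-isobutoxy-5,5-dimethylcyclohex-2-en-1-one, via aldehyde 5 (not isolated)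
Conditions: OsO4 (2 mol%), NaIO4, 2,6-lutidine, dioxane/H2O, rt; extraction; then NaBH4, MeOH, 0 °C
Reagents that add atoms: osmium tetroxide, O=[Os](=O)(=O)=O (oxygen carrier); sodium periodate, [Na+].[O-]I(=O)(=O)=O
Why: Lemieux–Johnson cleavage should take the monosubstituted alkene in preference to the conjugated β-alkoxy enone alkene, and borohydride reduces the aldehyde but not the vinylogous ester carbonyl, the stereocentre not being enolised.

Step 5
Reactants: 6 (S)-6-(2-hydroxyethyl)-3-isobutoxy-5,5-dimethylcyclohex-2-en-1-one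
Product: 7 (S)-6-[2-(TBS-oxy)ethyl]-3-isobutoxy-5,5-dimethylcyclohex-2-en-1-one
Conditions: TBSCl, imidazole, DMF, rt
Reagents that add atoms: tert-butyldimethylsilyl chloride, CC(C)(C)[Si](C)(C)Cl
Why: Silylation of the primary alcohol masks the C3 chain as a saturated ether, so that no alkene sits near the enone at the photochemical step and no alkoxide can add to the enone formed next.

Step 6
Reactants: 7 (S)-6-[2-(TBS-oxy)ethyl]-3-isobutoxy-5,5-dimethylcyclohex-2-en-1-one
Product: 9 (R)-4-[2-(TBS-oxy)ethyl]-5,5-dimethylcyclohex-2-en-1-one, via allylic alcohol 8 (not isolated)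
Conditions: iBu2AlH, CH2Cl2, −78 °C; then 1 M aq. HCl, THF, 0 °C
Reagents that add atoms: water, O
Why: Stork–Danheiser transposition: 1,2-reduction of the vinylogous ester and acid hydrolysis of the 3-alkoxy allylic alcohol with loss of water move the carbonyl to the former enol ether carbon (future C8) and leave the stereocentre, now γ, untouched.

Step 7
Reactants: 9 (R)-4-[2-(TBS-oxy)ethyl]-5,5-dimethylcyclohex-2-en-1-one
Product: 10 (4S)-4-[2-(TBS-oxy)ethyl]-2,3-epoxy-5,5-dimethylcyclohexan-1-one (epoxide trans to the side chain)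
Conditions: 30% aq. H2O2, NaOH (cat.), MeOH, 0 °C
Reagents that add atoms: hydrogen peroxide, OO
Why: Weitz–Scheffer nucleophilic epoxidation: hydroperoxide adds to the enone β-carbon anti to the neighbouring side chain and closes to the trans epoxide, whose two new centres are removed in step 8.

Step 8
Reactants: 10 (4S)-4-[2-(TBS-oxy)ethyl]-2,3-epoxy-5,5-dimethylcyclohexan-1-one
Product: 11 (R)-4-[2-(TBS-oxy)ethyl]-2-methoxy-5,5-dimethylcyclohex-2-en-1-one
Conditions: NaOMe (0.3 equiv), MeOH, rt
Reagents that add atoms: methanol, CO (delivered as sodium methoxide)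
Why: Base-mediated conversion of an α,β-epoxy ketone into a 2-alkoxy enone: methoxide opens the epoxide at the α-carbon and E1cB loss of the β-hydroxyl follows, which places the future C5 oxygen and leaves the C8 carbonyl with α-hydrogens only at C1.

Step 9
Reactants: 11 (R)-4-[2-(TBS-oxy)ethyl]-2-methoxy-5,5-dimethylcyclohex-2-en-1-one; 12 isobutyraldehyde (2-methylpropanal)
Product: 13 (4R)-4-[2-(TBS-oxy)ethyl]-6-(1-hydroxy-2-methylpropyl)-2-methoxy-5,5-dimethylcyclohex-2-en-1-one (epimers at C6 and at the carbinol carbon)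
Conditions: LiN(iPr)2, THF, −78 °C; then 12; AcOH quench at −78 °C
Reagents that add atoms: none
Why: Kinetic α′-enolate formation of the 2-alkoxy enone (the CH2 next to CMe2, the γ-hydrogen at the stereocentre staying untouched) and aldol addition attach the C1 side chain; the two new centres are not controlled because one is made planar in step 10 and the other is oxidised in step 15.

Step 10
Reactants: 13 (4R)-4-[2-(TBS-oxy)ethyl]-6-(1-hydroxy-2-methylpropyl)-2-methoxy-5,5-dimethylcyclohex-2-en-1-one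
Product: 15 (5R)-2-(TBS-oxy)-3-[1-(TBS-oxy)-2-methylpropyl]-5-[2-(TBS-oxy)ethyl]-4,4-dimethylcyclohex-2-en-1-one, via bis-silyl dienol ether 14 (not isolated)
Conditions: TBSOTf (2.5 equiv), Et3N, CH2Cl2, −78 to 0 °C; then oxalic acid (cat.), THF/H2O, 0 °C
Reagents that add atoms: tert-butyldimethylsilyl triflate, CC(C)(C)[Si](C)(C)OS(=O)(=O)C(F)(F)F; water, O
Why: Soft enolisation (silyl triflate/amine) silylates the alcohol and converts the C8 ketone into its silyl enol ether towards C1, the only α-CH (the γ-hydrogen at C3 is the competing site, see step 9), and the unhindered methyl enol ether is then hydrolysed (protonation at C4) in preference to the tetrasubstituted silyl enol ether, so the 2-silyloxy enone forms with the C1=C8 regiochemistry fixed.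

Step 11
Reactants: 15 (5R)-2-(TBS-oxy)-3-[1-(TBS-oxy)-2-methylpropyl]-5-[2-(TBS-oxy)ethyl]-4,4-dimethylcyclohex-2-en-1-one; 16 1,1-dimethoxyethene
Product: 17 7,7-dimethoxy-1-(TBS-oxy)-6-[1-(TBS-oxy)-2-methylpropyl]-4-[2-(TBS-oxy)ethyl]-5,5-dimethylbicyclo[4.2.0]octan-2-one (cis-fused; cyclobutane anti to the C4 side chain; in core numbering the ketal carbon C7 is on C1 and the methylene C6 on C8)
Conditions: hν (medium-pressure Hg lamp, Pyrex, λ > 300 nm), 16 (15 equiv), degassed cyclohexane, 0 °C
Reagents that add atoms: none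
Why: Excitation (n→π*) and intersystem crossing give the triplet enone, which combines with the electron-rich ketene acetal to a triplet 1,4-biradical and, after spin inversion, to the cyclobutane, the acetal carbon C7 bonding to the β-carbon C1 and the methylene C6 to C8 (head-to-tail). The closest known reaction type is the enone–alkene [2+2] photocycloaddition of cyclohexenones and 2-silyloxy enones with 1,1-dialkoxyethenes. The four-membered ring C1–C7–C6–C8 is closed by intermolecular two-bond union across C1=C8, the second bond forming by recombination of the 1,4-biradical to the cis-fused bicyclo[4.2.0]octanone. C1 and C8 are set together by the face of ring A that is attacked: with the C3 chain pseudo-equatorial in the half-chair, the pseudo-axial C2 methyl covers the face on the side of that chain, so the alkene should add to the opposite face, and closure on that same face gives the cis fusion. The step needs head-to-tail orientation, cis fusion and addition anti to the C3 chain; the first is secured by the donor alkene and the polarity of the excited enone, the other two by the C2/C3 substitution and the short lifetime of the fully substituted biradical. A saturated, silyl-protected C3 chain and C1 side chain keep intramolecular cycloaddition and hydroxyl quenching out.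

Step 12
Reactants: 17 the photoadduct
Product: 18 2-allyl-7,7-dimethoxy-1-(TBS-oxy)-6-[1-(TBS-oxy)-2-methylpropyl]-4-[2-(TBS-oxy)ethyl]-5,5-dimethylbicyclo[4.2.0]octan-2-ol (C2 epimers; C2 is core C5)
Conditions: CH2=CHCH2MgBr, THF, −78 °C; then H2O
Reagents that add atoms: allylmagnesium bromide, C=CC[Mg]Br
Why: Grignard 1,2-addition of the allyl reagent (six-centre transition state, little enolisation) to the hindered α-silyloxy ketone installs the future C5 substituent; the carbinol configuration is not controlled and is lost on ionisation in step 13.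

Step 13
Reactants: 18 the allyl carbinol
Product: 19 5-allyl-7,7-dimethoxy-2,2-dimethyl-3-[2-(TBS-oxy)ethyl]-1-[1-(TBS-oxy)-2-methylpropyl]bicyclo[3.2.1]octan-8-one (C3 chain anti to the C6–C7 bridge)
Conditions: BF3·OEt2 (1.2 equiv), CH2Cl2, −78 to −30 °C
Reagents that add atoms: none
Why: Semipinacol (pinacol-type) rearrangement with cyclobutane-to-cyclopentane ring expansion: ionisation of the tertiary carbinol gives a cyclobutylcarbinyl cation in which the exocyclic cyclobutane bond C8–C6, aligned with the empty orbital and pushed by the C8 silyloxy oxygen, migrates suprafacially to C5, so that C8 becomes the bridge ketone and C5 is set with the C6–C7 bridge on the face it already occupied, anti to the C3 chain.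

Step 14
Reactants: 19 the bicyclo[3.2.1]octan-8-one
Product: 20 5-allyl-3-(2-hydroxyethyl)-1-(1-hydroxy-2-methylpropyl)-2,2-dimethylbicyclo[3.2.1]octane-7,8-dione
Conditions: 48% aq. HF, MeCN, rt
Reagents that add atoms: water, O
Why: Aqueous HF cleaves both silyl ethers and hydrolyses the dimethyl ketal (desilylation and acetal hydrolysis) while the allyl group is inert, and retro-aldol loss of the C1 side chain would need a bridgehead enolate and is not expected.

Step 15
Reactants: 20 the diol dione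
Product: 21 2-(5-allyl-1-isobutyryl-2,2-dimethyl-7,8-dioxobicyclo[3.2.1]octan-3-yl)acetaldehyde
Conditions: Dess–Martin periodinane (2.5 equiv), CH2Cl2, rt
Reagents that add atoms: none
Why: Dess–Martin oxidation converts the primary alcohol into the aldehyde and the hindered secondary alcohol into the isobutyryl ketone under non-basic conditions, which removes the uncontrolled carbinol centre.

Step 16
Reactants: 21 the keto aldehyde
Product: 22 5-allyl-1-isobutyryl-2,2-dimethyl-3-(3-methylbut-2-enyl)bicyclo[3.2.1]octane-7,8-dione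
Conditions: iPrPPh3+ I−, KN(SiMe3)2, THF, 0 °C; then 21, −78 to 0 °C
Reagents that add atoms: isopropyltriphenylphosphonium iodide, CC(C)[P+](c1ccccc1)(c1ccccc1)c1ccccc1.[I-]
Why: Wittig olefination with the non-stabilised isopropylidene ylide is selective for the aldehyde over the three hindered ketones and completes the C3 prenyl group.

Step 17
Reactants: 22 the C3-prenyl C5-allyl triketone
Product: 23 1-isobutyryl-2,2-dimethyl-3,5-bis(3-methylbut-2-enyl)bicyclo[3.2.1]octane-7,8-dione
Conditions: second-generation Grubbs catalyst RuCl2(=CHPh)(H2IMes)(PCy3) (5 mol%), 2-methylbut-2-ene/CH2Cl2, 40 °C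
Reagents that add atoms: 2-methylbut-2-ene, CC=C(C)C
Why: Olefin cross-metathesis of the terminal allyl group with excess 2-methylbut-2-ene gives the trisubstituted prenyl alkene, while the prenyl group already present can only undergo degenerate exchange.

Step 18
Reactants: 23 the bis-prenyl triketone
Product: 24 6-hydroxy-1-isobutyryl-2,2-dimethyl-3,5-bis(3-methylbut-2-enyl)bicyclo[3.2.1]octane-7,8-dione (OH exo, syn to C8)
Conditions: KN(SiMe3)2, THF, −78 °C; then 3-phenyl-2-(phenylsulfonyl)oxaziridine; AcOH quench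
Reagents that add atoms: 3-phenyl-2-(phenylsulfonyl)oxaziridine, O=S(=O)(c1ccccc1)N1OC1c1ccccc1
Why: Enolate oxidation with an N-sulfonyloxaziridine (Davis hydroxylation): C6 is the only enolisable ring position (C1 and C5 are quaternary bridgeheads, and the isobutyryl methine is much slower to deprotonate), and oxygen is delivered to the open exo face; this centre is made planar again in step 22.

Step 19
Reactants: 24 the α-hydroxy ketone
Product: 25 1-isobutyryl-2,2-dimethyl-3,5-bis(3-methylbut-2-enyl)-6-(TES-oxy)bicyclo[3.2.1]octane-7,8-dione (OTES exo)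
Conditions: TESCl, imidazole, DMF, 0 °C to rt
Reagents that add atoms: triethylsilyl chloride, CC[Si](Cl)(CC)CC
Why: Silylation of the secondary α-hydroxy ketone gives an α-silyloxy ketone whose enolate can be formed without a free hydroxyl.

Step 20
Reactants: 26 2-methylbut-3-yn-2-ol
Product: 27 triethyl[(2-methylbut-3-yn-2-yl)oxy]silane
Conditions: TESCl, imidazole, DMAP (cat.), DMF, rt
Reagents that add atoms: triethylsilyl chloride, CC[Si](Cl)(CC)CC
Why: Silylation of the tertiary propargylic alcohol protects the hydroxyl against the organolithium and enolate steps that follow.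

Step 21
Reactants: 27 triethyl[(2-methylbut-3-yn-2-yl)oxy]silane
Product: 28 4-methyl-4-(TES-oxy)pent-2-ynal
Conditions: nBuLi, THF, −78 °C; then DMF; inverse quench into cold aq. KH2PO4
Reagents that add atoms: N,N-dimethylformamide, CN(C)C=O
Why: Formylation of the lithium acetylide with DMF, followed by inverse quench into phosphate buffer, releases the ynal without conjugate addition of dimethylamine.

Step 22
Reactants: 25 the α-silyloxy ketone; 28 4-methyl-4-(TES-oxy)pent-2-ynal
Product: 29 6-[1-hydroxy-4-methyl-4-(TES-oxy)pent-2-ynyl]-1-isobutyryl-2,2-dimethyl-3,5-bis(3-methylbut-2-enyl)-6-(TES-oxy)bicyclo[3.2.1]octane-7,8-dione (carbon chain exo, OTES endo; carbinol epimers)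
Conditions: LiN(iPr)2, THF, −78 °C; then 28; AcOH quench at −78 °C
Reagents that add atoms: none
Why: Aldol addition of the lithium enolate of the α-silyloxy ketone to the ynal: the electrophile approaches C6 from the exo face (syn to the C8 bridge), the endo face being covered by the axial hydrogen on C3 of the three-carbon bridge, which sets C6 with the carbon chain exo and the oxygen endo as in the target; the propargylic carbinol centre is uncontrolled and is oxidised in step 24.

Step 23
Reactants: 29 the aldol adduct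
Product: 30 6-hydroxy-6-(1,4-dihydroxy-4-methylpent-2-ynyl)-1-isobutyryl-2,2-dimethyl-3,5-bis(3-methylbut-2-enyl)bicyclo[3.2.1]octane-7,8-dione
Conditions: HF·pyridine, THF, 0 °C to rt
Reagents that add atoms: none
Why: Fluoride-mediated desilylation under acidic conditions (no retro-aldol) removes both triethylsilyl groups; it precedes the oxidation so that any 1,4-silyl shift between the vicinal oxygens during step 22 is without consequence.

Step 24
Reactants: 30 the triol
Product: 31 6-hydroxy-6-(4-hydroxy-4-methylpent-2-ynoyl)-1-isobutyryl-2,2-dimethyl-3,5-bis(3-methylbut-2-enyl)bicyclo[3.2.1]octane-7,8-dione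
Conditions: MnO2 (activated, excess), CH2Cl2, rt
Reagents that add atoms: none
Why: MnO2 oxidises the propargylic secondary alcohol chemoselectively to the ynone and leaves the two tertiary alcohols and the prenyl groups untouched.

Step 25
Reactants: 31 the ynone
Product: 32 CNP0190794.1, 6-hydroxy-6-[(Z)-4-hydroxy-4-methylpent-2-enoyl]-1-isobutyryl-2,2-dimethyl-3,5-bis(3-methylbut-2-enyl)bicyclo[3.2.1]octane-7,8-dione
Conditions: H2 (1 atm), Pd/CaCO3 poisoned with Pb(OAc)2 (Lindlar catalyst), quinoline, EtOAc, rt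
Reagents that add atoms: none
Why: Lindlar semihydrogenation adds H2 syn to the alkyne and should stop at the Z-enone, the trisubstituted prenyl alkenes not being reduced on the poisoned catalyst.

**Compound list**

1 | dimedone | CC1(C)CC(=O)CC(=O)C1 | starting material
2 | 3-isobutoxy-5,5-dimethylcyclohex-2-en-1-one | CC(C)COC1=CC(=O)CC(C)(C)C1 | intermediate
3 | allyl 5-isobutoxy-3,3-dimethylcyclohexa-1,5-dien-1-yl carbonate | C=CCOC(=O)OC1=CC(C)(C)CC(OCC(C)C)=C1 | intermediate
4 | (S)-6-allyl-3-isobutoxy-5,5-dimethylcyclohex-2-en-1-one | C=CC[C@@H]1C(=O)C=C(OCC(C)C)CC1(C)C | intermediate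
5 | 2-[(1S)-4-isobutoxy-6,6-dimethyl-2-oxocyclohex-3-en-1-yl]acetaldehyde | O=CC[C@@H]1C(=O)C=C(OCC(C)C)CC1(C)C | intermediate (not isolated)
6 | (S)-6-(2-hydroxyethyl)-3-isobutoxy-5,5-dimethylcyclohex-2-en-1-one | OCC[C@@H]1C(=O)C=C(OCC(C)C)CC1(C)C | intermediate
7 | (S)-6-[2-(TBS-oxy)ethyl]-3-isobutoxy-5,5-dimethylcyclohex-2-en-1-one | CC(C)(C)[Si](C)(C)OCC[C@@H]1C(=O)C=C(OCC(C)C)CC1(C)C | intermediate
8 | (6S)-6-[2-(TBS-oxy)ethyl]-3-isobutoxy-5,5-dimethylcyclohex-2-en-1-ol (C1 epimers) | CC(C)(C)[Si](C)(C)OCC[C@@H]1C(O)C=C(OCC(C)C)CC1(C)C | intermediate (not isolated)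
9 | (R)-4-[2-(TBS-oxy)ethyl]-5,5-dimethylcyclohex-2-en-1-one | CC(C)(C)[Si](C)(C)OCC[C@@H]1C=CC(=O)CC1(C)C | intermediate
10 | (4S)-4-[2-(TBS-oxy)ethyl]-2,3-epoxy-5,5-dimethylcyclohexan-1-one, epoxide trans to the side chain | CC(C)(C)[Si](C)(C)OCC[C@@H]1[C@H]2O[C@H]2C(=O)CC1(C)C | intermediate
11 | (R)-4-[2-(TBS-oxy)ethyl]-2-methoxy-5,5-dimethylcyclohex-2-en-1-one | CC(C)(C)[Si](C)(C)OCC[C@@H]1C=C(OC)C(=O)CC1(C)C | intermediate
12 | isobutyraldehyde | CC(C)C=O | starting material
13 | (4R)-4-[2-(TBS-oxy)ethyl]-6-(1-hydroxy-2-methylpropyl)-2-methoxy-5,5-dimethylcyclohex-2-en-1-one (epimers at C6 and carbinol) | CC(C)(C)[Si](C)(C)OCC[C@@H]1C=C(OC)C(=O)C(C(O)C(C)C)C1(C)C | intermediate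
14 | 2-methoxy-3-(TBS-oxy)-4-[1-(TBS-oxy)-2-methylpropyl]-6-[2-(TBS-oxy)ethyl]-5,5-dimethylcyclohexa-1,3-diene (C6 configuration as in 13) | CC(C)(C)[Si](C)(C)OCC[C@@H]1C=C(OC)C(O[Si](C)(C)C(C)(C)C)=C(C(O[Si](C)(C)C(C)(C)C)C(C)C)C1(C)C | intermediate (not isolated)
15 | (5R)-2-(TBS-oxy)-3-[1-(TBS-oxy)-2-methylpropyl]-5-[2-(TBS-oxy)ethyl]-4,4-dimethylcyclohex-2-en-1-one | CC(C)(C)[Si](C)(C)OCC[C@@H]1CC(=O)C(O[Si](C)(C)C(C)(C)C)=C(C(O[Si](C)(C)C(C)(C)C)C(C)C)C1(C)C | intermediate (key-step precursor)
16 | 1,1-dimethoxyethene | C=C(OC)OC | starting material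
17 | 7,7-dimethoxy-1-(TBS-oxy)-6-[1-(TBS-oxy)-2-methylpropyl]-4-[2-(TBS-oxy)ethyl]-5,5-dimethylbicyclo[4.2.0]octan-2-one, cis-fused, cyclobutane anti to the C4 chain | CC(C)(C)[Si](C)(C)OCC[C@@H]1CC(=O)[C@@]2(O[Si](C)(C)C(C)(C)C)CC(OC)(OC)[C@@]2(C(O[Si](C)(C)C(C)(C)C)C(C)C)C1(C)C | intermediate (key-step product)
18 | 2-allyl-7,7-dimethoxy-1-(TBS-oxy)-6-[1-(TBS-oxy)-2-methylpropyl]-4-[2-(TBS-oxy)ethyl]-5,5-dimethylbicyclo[4.2.0]octan-2-ol (C2 epimers) | CC(C)(C)[Si](C)(C)OCC[C@@H]1CC(O)(CC=C)[C@@]2(O[Si](C)(C)C(C)(C)C)CC(OC)(OC)[C@@]2(C(O[Si](C)(C)C(C)(C)C)C(C)C)C1(C)C | intermediate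
19 | 5-allyl-7,7-dimethoxy-2,2-dimethyl-3-[2-(TBS-oxy)ethyl]-1-[1-(TBS-oxy)-2-methylpropyl]bicyclo[3.2.1]octan-8-one, C3 chain anti to the C6–C7 bridge | CC(C)(C)[Si](C)(C)OCC[C@@H]1C[C@]2(CC=C)C(=O)[C@@](C(O[Si](C)(C)C(C)(C)C)C(C)C)(C(OC)(OC)C2)C1(C)C | intermediate
20 | 5-allyl-3-(2-hydroxyethyl)-1-(1-hydroxy-2-methylpropyl)-2,2-dimethylbicyclo[3.2.1]octane-7,8-dione | OCC[C@@H]1C[C@]2(CC=C)C(=O)[C@@](C(O)C(C)C)(C(=O)C2)C1(C)C | intermediate
21 | 2-(5-allyl-1-isobutyryl-2,2-dimethyl-7,8-dioxobicyclo[3.2.1]octan-3-yl)acetaldehyde | O=CC[C@@H]1C[C@]2(CC=C)C(=O)[C@@](C(=O)C(C)C)(C(=O)C2)C1(C)C | intermediate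
22 | 5-allyl-1-isobutyryl-2,2-dimethyl-3-(3-methylbut-2-enyl)bicyclo[3.2.1]octane-7,8-dione | CC(C)=CC[C@@H]1C[C@]2(CC=C)C(=O)[C@@](C(=O)C(C)C)(C(=O)C2)C1(C)C | intermediate
23 | 1-isobutyryl-2,2-dimethyl-3,5-bis(3-methylbut-2-enyl)bicyclo[3.2.1]octane-7,8-dione | CC(C)=CC[C@@H]1C[C@]2(CC=C(C)C)C(=O)[C@@](C(=O)C(C)C)(C(=O)C2)C1(C)C | intermediate
24 | 6-exo-hydroxy derivative of 23 | CC(C)=CC[C@@H]1C[C@]2(CC=C(C)C)C(=O)[C@@](C(=O)C(C)C)(C(=O)[C@H]2O)C1(C)C | intermediate
25 | 6-exo-(TES-oxy) derivative of 23 | CC(C)=CC[C@@H]1C[C@]2(CC=C(C)C)C(=O)[C@@](C(=O)C(C)C)(C(=O)[C@H]2O[Si](CC)(CC)CC)C1(C)C | intermediate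
26 | 2-methylbut-3-yn-2-ol | CC(C)(O)C#C | starting material
27 | triethyl[(2-methylbut-3-yn-2-yl)oxy]silane | CC[Si](CC)(CC)OC(C)(C)C#C | intermediate
28 | 4-methyl-4-(TES-oxy)pent-2-ynal | CC[Si](CC)(CC)OC(C)(C)C#CC=O | intermediate
29 | 6-[1-hydroxy-4-methyl-4-(TES-oxy)pent-2-ynyl]-6-(TES-oxy) derivative of 23, chain exo, OTES endo, carbinol epimers | CC(C)=CC[C@@H]1C[C@]2(CC=C(C)C)C(=O)[C@@](C(=O)C(C)C)(C(=O)[C@@]2(O[Si](CC)(CC)CC)C(O)C#CC(C)(C)O[Si](CC)(CC)CC)C1(C)C | intermediate
30 | 6-hydroxy-6-(1,4-dihydroxy-4-methylpent-2-ynyl) derivative of 23 | CC(C)=CC[C@@H]1C[C@]2(CC=C(C)C)C(=O)[C@@](C(=O)C(C)C)(C(=O)[C@@]2(O)C(O)C#CC(C)(C)O)C1(C)C | intermediate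
31 | 6-hydroxy-6-(4-hydroxy-4-methylpent-2-ynoyl) derivative of 23 | CC(C)=CC[C@@H]1C[C@]2(CC=C(C)C)C(=O)[C@@](C(=O)C(C)C)(C(=O)[C@@]2(O)C(=O)C#CC(C)(C)O)C1(C)C | intermediate
32 | CNP0190794.1 | CC(C)=CC[C@@H]1C[C@]2(CC=C(C)C)C(=O)[C@@](C(=O)C(C)C)(C(=O)[C@@]2(O)C(=O)/C=C\C(C)(C)O)C1(C)C | target

**Step count**

Total: 25 steps (23 in the main line from dimedone, 2 for the ynal 28). Longest linear sequence: 23 steps (steps 1–19 and 22–25).

**Steps most likely to fail**

Step 11. The excited enone carries a tetrasubstituted alkene next to a quaternary carbon, so it may decay or react elsewhere (hydrogen abstraction from the side chain, oxetane formation at the carbonyl) faster than it is captured. The biradical may also close to the trans-fused ring, which cannot be corrected by epimerisation because C8 is quaternary, or the facial preference may be low. The fallback forms the same two bonds in the ground state by a suprafacial ketene–enol ether cycloaddition; it sets out from 15 and returns at 17. Luche reduction of 15 (NaBH4, CeCl3·7H2O, MeOH) would give the allylic alcohol F1, and acetylation (Ac2O, pyridine, DMAP) the acetate F2, in which the silyl enol ether is no longer conjugated. Dichloroketene (from Cl3CCOCl and Zn(Cu) couple in Et2O) should add to it with the carbonyl carbon on C1 and the CCl2 carbon on C8 to give the cis-fused dichlorocyclobutanone F3. Zn/AcOH would remove the chlorines to give the cyclobutanone F4, and HC(OMe)3/MeOH/PPTS would give the ketal acetate F5. K2CO3/MeOH would free the ketal alcohol F6, and Dess–Martin oxidation would return 17.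

Step 13. The Lewis acid may ionise the ketal or strip silyl groups before the unactivated tertiary carbinol ionises, which would open the cyclobutane in a retro-aldol sense instead of shifting C6. The fallback makes the carbinol allylic, so that it ionises under mild Brønsted acid, and builds the C5 prenyl group afterwards; it sets out from 17 and returns at 23. Vinylmagnesium bromide would give the vinyl carbinol F7, and PPTS in CH2Cl2 should ionise it to an allyl cation that undergoes the same C8-to-C5 shift to the 5-vinyl bicyclic ketone F8. Hydroboration with 9-BBN and oxidation with NaBO3·4H2O would give the primary alcohol F9. Aqueous HF would give the triol dione F10, Dess–Martin oxidation the dialdehyde F11, and a double Wittig reaction with isopropylidenetriphenylphosphorane would give 23.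

Step 22. The fully substituted enolate next to the quaternary C5 may add slowly and reversibly (retro-aldol on warming), or the shielded endo hydrogen at C6 may resist deprotonation by the bulky amide. The fallback replaces the lithium aldol by a Mukaiyama aldol through an isolated enol silane; it sets out from 25 and returns at 29. Soft enolisation of 25 with TESOTf/Et3N would give the enediol bis(triethylsilyl) ether F12. Its BF3·OEt2-promoted addition to 28 at −78 °C, made irreversible by silyl transfer, should take place at the less hindered C6 from the exo face and give 29.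

Further compounds
F1 | step 11 | 2-(TBS-oxy)-3-[1-(TBS-oxy)-2-methylpropyl]-5-[2-(TBS-oxy)ethyl]-4,4-dimethylcyclohex-2-en-1-ol (C1 epimers) | CC(C)(C)[Si](C)(C)OCC[C@@H]1CC(O)C(O[Si](C)(C)C(C)(C)C)=C(C(O[Si](C)(C)C(C)(C)C)C(C)C)C1(C)C
F2 | step 11 | acetate of F1 | CC(C)(C)[Si](C)(C)OCC[C@@H]1CC(OC(C)=O)C(O[Si](C)(C)C(C)(C)C)=C(C(O[Si](C)(C)C(C)(C)C)C(C)C)C1(C)C
F3 | step 11 | 8,8-dichloro-1-(TBS-oxy)-6-[1-(TBS-oxy)-2-methylpropyl]-4-[2-(TBS-oxy)ethyl]-5,5-dimethyl-7-oxobicyclo[4.2.0]octan-2-yl acetate | CC(C)(C)[Si](C)(C)OCC[C@@H]1CC(OC(C)=O)[C@@]2(O[Si](C)(C)C(C)(C)C)C(Cl)(Cl)C(=O)[C@@]2(C(O[Si](C)(C)C(C)(C)C)C(C)C)C1(C)C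
F4 | step 11 | 1-(TBS-oxy)-6-[1-(TBS-oxy)-2-methylpropyl]-4-[2-(TBS-oxy)ethyl]-5,5-dimethyl-7-oxobicyclo[4.2.0]octan-2-yl acetate | CC(C)(C)[Si](C)(C)OCC[C@@H]1CC(OC(C)=O)[C@@]2(O[Si](C)(C)C(C)(C)C)CC(=O)[C@@]2(C(O[Si](C)(C)C(C)(C)C)C(C)C)C1(C)C
F5 | step 11 | 7,7-dimethoxy-1-(TBS-oxy)-6-[1-(TBS-oxy)-2-methylpropyl]-4-[2-(TBS-oxy)ethyl]-5,5-dimethylbicyclo[4.2.0]octan-2-yl acetate | CC(C)(C)[Si](C)(C)OCC[C@@H]1CC(OC(C)=O)[C@@]2(O[Si](C)(C)C(C)(C)C)CC(OC)(OC)[C@@]2(C(O[Si](C)(C)C(C)(C)C)C(C)C)C1(C)C
F6 | step 11 | 7,7-dimethoxy-1-(TBS-oxy)-6-[1-(TBS-oxy)-2-methylpropyl]-4-[2-(TBS-oxy)ethyl]-5,5-dimethylbicyclo[4.2.0]octan-2-ol | CC(C)(C)[Si](C)(C)OCC[C@@H]1CC(O)[C@@]2(O[Si](C)(C)C(C)(C)C)CC(OC)(OC)[C@@]2(C(O[Si](C)(C)C(C)(C)C)C(C)C)C1(C)C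
F7 | step 13 | 7,7-dimethoxy-1-(TBS-oxy)-6-[1-(TBS-oxy)-2-methylpropyl]-4-[2-(TBS-oxy)ethyl]-5,5-dimethyl-2-vinylbicyclo[4.2.0]octan-2-ol | CC(C)(C)[Si](C)(C)OCC[C@@H]1CC(O)(C=C)[C@@]2(O[Si](C)(C)C(C)(C)C)CC(OC)(OC)[C@@]2(C(O[Si](C)(C)C(C)(C)C)C(C)C)C1(C)C
F8 | step 13 | 7,7-dimethoxy-2,2-dimethyl-3-[2-(TBS-oxy)ethyl]-1-[1-(TBS-oxy)-2-methylpropyl]-5-vinylbicyclo[3.2.1]octan-8-one | CC(C)(C)[Si](C)(C)OCC[C@@H]1C[C@]2(C=C)C(=O)[C@@](C(O[Si](C)(C)C(C)(C)C)C(C)C)(C(OC)(OC)C2)C1(C)C
F9 | step 13 | 5-(2-hydroxyethyl)-7,7-dimethoxy-2,2-dimethyl-3-[2-(TBS-oxy)ethyl]-1-[1-(TBS-oxy)-2-methylpropyl]bicyclo[3.2.1]octan-8-one | CC(C)(C)[Si](C)(C)OCC[C@@H]1C[C@]2(CCO)C(=O)[C@@](C(O[Si](C)(C)C(C)(C)C)C(C)C)(C(OC)(OC)C2)C1(C)C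
F10 | step 13 | 3,5-bis(2-hydroxyethyl)-1-(1-hydroxy-2-methylpropyl)-2,2-dimethylbicyclo[3.2.1]octane-7,8-dione | OCC[C@@H]1C[C@]2(CCO)C(=O)[C@@](C(O)C(C)C)(C(=O)C2)C1(C)C
F11 | step 13 | 2,2'-(1-isobutyryl-2,2-dimethyl-7,8-dioxobicyclo[3.2.1]octane-3,5-diyl)diacetaldehyde | O=CC[C@@H]1C[C@]2(CC=O)C(=O)[C@@](C(=O)C(C)C)(C(=O)C2)C1(C)C
F12 | step 22 | 1-isobutyryl-2,2-dimethyl-3,5-bis(3-methylbut-2-enyl)-6,7-bis(TES-oxy)bicyclo[3.2.1]oct-6-en-8-one | CC(C)=CC[C@@H]1C[C@]2(CC=C(C)C)C(=O)[C@@](C(=O)C(C)C)(C(O[Si](CC)(CC)CC)=C2O[Si](CC)(CC)CC)C1(C)C
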